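The benzene ring (numbered from the acylated carbon C1) is built on the side chain, not alkylated. C2(OH), C3(alkyl) and C4(OH) form a 2-alkylmalonyl unit. The carbinol oxygen on side-chain C3' lies δ to C2, so these atoms equal a 3-acyl δ-lactone. C5(H), C6(OH), C1 and the isobutyryl group equal 5-methylhexane-2,4-dione. Everything rests on disconnecting the C1–C2 bond. One Claisen cyclisation forms this bond, breaks the lactone C2–O bond to free the tertiary alcohol, and aromatises. Its precursor is the (6S)-6-methyl-6-(4-methylpent-3-enyl) δ-lactone carrying a 6-methyl-3,5-dioxoheptanoyl chain at C3. The stereocentre comes from Sharpless epoxidation of geraniol.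

Key step: step 10

Remarks on the chemistry.
- The target SMILES encodes S at the carbinol carbon (OH > CH2CH2Ar > CH2CH2CH=CMe2 > CH3). The same spatial arrangement is S in the open-chain intermediates and 6S in the lactones.
- All lactones are C3 epimer mixtures. The polyketones are keto–enol mixtures and are drawn as keto forms. The silyl enol ethers are drawn as one regio- and double-bond isomer.
- Enantiomeric purity is fixed by the epoxidation. It should be checked at the 1,3-diol by chiral HPLC or through the Mosher ester of the primary hydroxyl.

Step 1
Reactants: 1 geraniol, (2E)-3,7-dimethylocta-2,6-dien-1-ol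
Product: 2 (2S,3S)-2,3-epoxygeraniol, [(2S,3S)-3-methyl-3-(4-methylpent-3-en-1-yl)oxiran-2-yl]methanol
Conditions: Ti(OiPr)4 (5 mol %), L-(+)-diethyl tartrate (6 mol %), anhydrous t-BuOOH in decane, 4 Å MS, CH2Cl2, −20 °C
Reagents that add atoms: tert-butyl hydroperoxide, CC(C)(C)OO
Why: Katsuki–Sharpless asymmetric epoxidation: the titanium tartrate catalyst binds the allylic hydroxyl, so only the 2,3-alkene is oxidised while the 6,7-alkene is left alone, and with the L-(+)-tartrate the oxygen reaches the face that gives the (2S,3S)-epoxide, which fixes C3, the only stereocentre that survives into the target.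

Step 2
Reactants: 2 (2S,3S)-2,3-epoxygeraniol
Product: 3 (3S)-3,7-dimethyloct-6-ene-1,3-diol
Conditions: NaAlH2(OCH2CH2OCH3)2 (Red-Al), THF, 0 °C to rt; aq. KNaC4H4O6 (Rochelle salt)
Reagents that add atoms: none
Why: Hydroxyl-directed reductive opening of a 2,3-epoxy alcohol: the aluminate formed at the C1 oxygen hands its hydride to C2, which is also the less substituted epoxide carbon, so the 1,3-diol results and the C3–O bond, hence the S configuration, is never broken.

Step 3
Reactants: 3 (3S)-3,7-dimethyloct-6-ene-1,3-diol
Product: 4 (3S)-1-iodo-3,7-dimethyloct-6-en-3-ol
Conditions: PPh3, imidazole and iodine premixed until the iodine colour has gone, then 3, CH2Cl2, 0 °C, dark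
Reagents that add atoms: iodine, II
Why: Appel-type iodination: only the unhindered primary hydroxyl forms the alkoxyphosphonium salt that iodide displaces by SN2, the tertiary hydroxyl is too crowded to react, and premixing the reagents leaves no free iodine that could trigger iodoetherification of the 6,7-alkene.

Step 4
Reactants: 4 (3S)-1-iodo-3,7-dimethyloct-6-en-3-ol; 5 diallyl malonate
Product: 7 allyl (3RS,6S)-6-methyl-6-(4-methylpent-3-en-1-yl)-2-oxooxane-3-carboxylate, via diallyl hydroxyalkylmalonate 6 (not isolated)
Conditions: NaH (2.0 equiv), 5 (2.5 equiv), THF, 0 °C to reflux until 4 is consumed; then toluene, 95–105 °C, THF and the toluene–allyl alcohol azeotrope distilled off; cold aq. NH4Cl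
Reagents that add atoms: none
Why: Malonic ester alkylation followed in the same flask by base-catalysed transesterification: the excess of the soft sodium enolate displaces the primary iodide by SN2 without double alkylation and is too weak a base to make the alkoxide that would close an oxetane, then the tertiary hydroxyl adds to one ester (6-exo-trig) and removal of allyl alcohol pulls the equilibrium to the lactone, which protects the carbinol and tells the two malonyl carbonyls apart, while the carbinol C–O bond is untouched and the new C3 centre is an irrelevant epimer mixture.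

Step 5
Reactants: 7 allyl (3RS,6S)-6-methyl-6-(4-methylpent-3-en-1-yl)-2-oxooxane-3-carboxylate
Product: 8 (3RS,6S)-6-methyl-6-(4-methylpent-3-en-1-yl)-2-oxooxane-3-carboxylic acid
Conditions: Pd(PPh3)4 (3 mol %), PhNHMe (2 equiv), THF, 0 °C to rt; extraction into cold aq. NaHCO3, citric acid to pH 3–4 at 0 °C, CH2Cl2; concentrated below 20 °C
Reagents that add atoms: none
Why: Tsuji–Trost deallylation: zerovalent palladium ionises only the allyl ester and the weakly basic, poorly acylated N-methylaniline captures the allyl unit, so the lactone is not opened, C3 is not allylated and, at or below room temperature, the malonic half acid does not lose CO2.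

Step 6
Reactants: 8 (3RS,6S)-6-methyl-6-(4-methylpent-3-en-1-yl)-2-oxooxane-3-carboxylic acid
Product: 9 (3RS,6S)-6-methyl-6-(4-methylpent-3-en-1-yl)-2-oxooxane-3-carbonyl chloride
Conditions: Me2C=C(Cl)NMe2 (1.05 equiv), CH2Cl2, 0 °C; the solution is used at once
Reagents that add atoms: 1-chloro-N,N,2-trimethylprop-1-en-1-amine, CC(C)=C(Cl)N(C)C
Why: Acid chloride formation with an α-chloroenamine (Ghosez reagent): the acid adds to the reagent and chloride collapses the acyloxyiminium ion to the acyl chloride and a neutral amide, so neither free HCl (danger for the alkene and the tertiary-alkyl lactone) nor an amine base (ketene from the acidic C3–H) is ever present.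

Step 7
Reactants: 10 5-methylhexane-2,4-dione
Product: 11 5-methyl-4-(trimethylsilyloxy)hex-3-en-2-one
Conditions: Me3SiCl, Et3N, pentane, rt; filtration under argon, concentration
Reagents that add atoms: chlorotrimethylsilane, C[Si](C)(C)Cl
Why: O-silylation of the strongly enolised β-diketone, a standard reaction, in which it does not matter which oxygen is silylated because the isomers interconvert by silyl shift and both lead to the same diene in the next step.

Step 8
Reactants: 11 5-methyl-4-(trimethylsilyloxy)hex-3-en-2-one
Product: 12 (3Z)-5-methyl-2,4-bis(trimethylsilyloxy)hexa-1,3-diene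
Conditions: LiN(iPr)2 (commercial solution), THF, −78 °C; Me3SiCl, −78 °C to rt; pentane, filtration; used fresh
Reagents that add atoms: chlorotrimethylsilane, C[Si](C)(C)Cl
Why: Kinetic deprotonation with a hindered amide base takes a proton of the unhindered CH3 group (α' in the 4-silyloxy enone, γ in its 2-silyloxy isomer) rather than the isopropyl methine, and O-silylation of the dienolate gives the 1,3-bis(silyloxy)diene, the standard two-step preparation of such masked β-dicarbonyl dianions, whose internal double-bond geometry is lost later.

Step 9
Reactants: 9 (3RS,6S)-6-methyl-6-(4-methylpent-3-en-1-yl)-2-oxooxane-3-carbonyl chloride; 12 (3Z)-5-methyl-2,4-bis(trimethylsilyloxy)hexa-1,3-diene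
Product: 14 (3RS,6S)-6-methyl-3-(6-methyl-3,5-dioxoheptanoyl)-6-(4-methylpent-3-en-1-yl)oxan-2-one, via silyl enol ether 13 (not isolated)
Conditions: 12 (1.5 equiv), CH2Cl2, −78 °C to rt, no base, no Lewis acid; pH 7 phosphate buffer, 0 °C; used crude
Reagents that add atoms: none
Why: Vinylogous Mukaiyama-type C-acylation: the terminal CH2 of a 1,3-bis(silyloxy)diene is its most nucleophilic carbon and is known to attack acid chlorides, malonyl half-ester chlorides included, without base or Lewis acid, so the acidic C3–H is not removed, the alkene and the lactone see no strong acid, and the work-up hydrolyses the remaining silyl enol ether 13 to 14.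

Step 10
Reactants: 14 (3RS,6S)-6-methyl-3-(6-methyl-3,5-dioxoheptanoyl)-6-(4-methylpent-3-en-1-yl)oxan-2-one
Product: 15 1-{2,4,6-trihydroxy-3-[(3S)-3-hydroxy-3,7-dimethyloct-6-en-1-yl]phenyl}-2-methylpropan-1-one (target)
Conditions: Mg(OCH3)2 (4 equiv), degassed MeOH, argon, rt to 60 °C; cold AcOH/NaOAc buffer (pH 5); work-up and chromatography never below pH 5
Reagents that add atoms: none
Why: Proposed new method: magnesium methoxide turns the 1,3,5-triketone part of 14 into chelated enolates, and of the two doubly activated methylenes only C4 of the acyl chain can reach the lactone carbonyl C2 through a six-membered transition state (C2 of the chain would close a four-membered ring), so it adds there, the tetrahedral intermediate expels the tertiary alkoxide, and the cyclohexane-1,3,5-trione enolises to the phloroglucinolate as an irreversible sink. The closest known reaction type is the base-mediated biomimetic Claisen (Dieckmann-type) cyclisation of 3,5,7-trioxoalkanoate esters and of 6-(2-oxoalkyl)-4-hydroxy-2-pyrones to 2,4,6-trihydroxyphenyl ketones, whereas a saturated δ-lactone as acyl acceptor and an alkyl group on the carbon next to it have not been shown. The only ring closed is the carbocycle, by a 6-(enolexo)-exo-trig attack, while the lactone ring is opened by acyl–oxygen cleavage. No stereocentre is created: the C3 epimers converge on a planar ring carbon, and the carbinol C–O bond is not touched, so S is retained. The step needs C-acylation at the lactone carbonyl rather than aldol closure, closure through oxygen or retro-Claisen cleavage, and four features of the substrate secure this: the aldol alternative (lactone C3 onto the isopropyl ketone) would have to build a quaternary spiro carbon next to a hindered, enolised carbonyl and cannot aromatise, the alkyl group makes C3–H the least acidic of the three activated sites so that the lactone carbonyl stays electrophilic, closure through oxygen or methanolysis of the lactone should be reversible under methoxide and feed the same pathway, and full enolate formation around the chelating magnesium ion shields the ketones from methoxide.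

Compound list
1 | geraniol | CC(C)=CCC/C(C)=C/CO | starting material
2 | (2S,3S)-2,3-epoxygeraniol | CC(C)=CCC[C@]1(C)O[C@H]1CO | intermediate
3 | (3S)-3,7-dimethyloct-6-ene-1,3-diol | CC(C)=CCC[C@](C)(O)CCO | intermediate
4 | (3S)-1-iodo-3,7-dimethyloct-6-en-3-ol | CC(C)=CCC[C@](C)(O)CCI | intermediate
5 | diallyl malonate | C=CCOC(=O)CC(=O)OCC=C | starting material
6 | diallyl 2-[(3S)-3-hydroxy-3,7-dimethyloct-6-en-1-yl]malonate | CC(C)=CCC[C@](C)(O)CCC(C(=O)OCC=C)C(=O)OCC=C | intermediate
7 | allyl (3RS,6S)-6-methyl-6-(4-methylpent-3-en-1-yl)-2-oxooxane-3-carboxylate | CC(C)=CCC[C@]1(C)OC(=O)C(C(=O)OCC=C)CC1 | intermediate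
8 | (3RS,6S)-6-methyl-6-(4-methylpent-3-en-1-yl)-2-oxooxane-3-carboxylic acid | CC(C)=CCC[C@]1(C)OC(=O)C(C(=O)O)CC1 | intermediate
9 | (3RS,6S)-6-methyl-6-(4-methylpent-3-en-1-yl)-2-oxooxane-3-carbonyl chloride | CC(C)=CCC[C@]1(C)OC(=O)C(C(=O)Cl)CC1 | intermediate
10 | 5-methylhexane-2,4-dione | CC(=O)CC(=O)C(C)C | starting material
11 | 5-methyl-4-(trimethylsilyloxy)hex-3-en-2-one | CC(=O)/C=C(\O[Si](C)(C)C)C(C)C | intermediate
12 | (3Z)-5-methyl-2,4-bis(trimethylsilyloxy)hexa-1,3-diene | C=C(O[Si](C)(C)C)/C=C(\O[Si](C)(C)C)C(C)C | intermediate
13 | (3RS,6S)-6-methyl-3-[6-methyl-3-oxo-5-(trimethylsilyloxy)hept-4-enoyl]-6-(4-methylpent-3-en-1-yl)oxan-2-one | CC(C)=CCC[C@]1(C)OC(=O)C(C(=O)CC(=O)/C=C(\O[Si](C)(C)C)C(C)C)CC1 | intermediate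
14 | (3RS,6S)-6-methyl-3-(6-methyl-3,5-dioxoheptanoyl)-6-(4-methylpent-3-en-1-yl)oxan-2-one | CC(C)=CCC[C@]1(C)OC(=O)C(C(=O)CC(=O)CC(=O)C(C)C)CC1 | intermediate
15 | 1-{2,4,6-trihydroxy-3-[(3S)-3-hydroxy-3,7-dimethyloct-6-en-1-yl]phenyl}-2-methylpropan-1-one | CC(C)=CCC[C@](C)(O)CCc1c(O)cc(O)c(C(=O)C(C)C)c1O | target

Total step count: 10. Longest linear sequence: 8 steps from geraniol (steps 1–6, 9 and 10). Steps 7 and 8 form the short branch.

Steps most likely to fail

**Step 10.**
- What may go wrong:
  - The enolates may close through oxygen and not revert.
  - Methoxide may cleave the chain by retro-Claisen attack.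
  - Complete enolisation of the β-keto lactone may switch off the acceptor.
  - The electron-rich product may be oxidised by air in base.
- Fallback: it gives up ring construction and alkylates a preformed ring, using known reaction types only. It sets out from 4 and comes back to the route at 15. Phloroglucinol is acylated with isobutyryl chloride and AlCl3 in CH2Cl2/nitromethane (Friedel–Crafts acylation) to give 2-methyl-1-(2,4,6-trihydroxyphenyl)propan-1-one F1. Its sodium salt (NaOCH3, MeOH, 50 °C, F1 in threefold excess) is then C-alkylated with iodide 4. This is the reaction type by which methyl, prenyl and geranyl halides are put on acylphloroglucinols. The free tertiary alcohol and the alkene are inert to this base. Slower reaction of the unactivated iodide, O-alkylation and double alkylation have to be accepted and dealt with by chromatography.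

**Step 9.**
- What may go wrong:
  - The α-branched malonyl chloride may lose HCl in a ketene-forming elimination.
  - Attack at the hindered acyl carbon may be sluggish and give way to O-acylation or silyl transfer.
  - The polyketone may cyclise prematurely during work-up.
- Fallback: it avoids the acid chloride and makes the same C–C bond by ester acylation of a β-diketone dianion at its terminal carbon. It sets out from 7 and 10 and bypasses 8, 9 and 11–13. The acidic C3–H of 7 is first masked as the sodium enolate (NaH, THF, 0 °C). This solution is added to an excess of the dilithium dianion of 10 (LiN(iPr)2, two equivalents per diketone, THF, 0 °C to rt) and quenched with cold pH 5 buffer. Attack at the allyl ester carbonyl gives 14 directly. Attack at the lactone carbonyl gives allyl 2-[(3S)-3-hydroxy-3,7-dimethyloct-6-en-1-yl]-8-methyl-3,5,7-trioxononanoate F2. F2 carries the same tetraketide chain and should fold in the same sense under the conditions of step 10, with loss of allyl alcohol. The fallback therefore comes back at 14 and, through F2, at 15.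

**Step 4.**
- What may go wrong:
  - Double alkylation of the malonate may occur.
  - The transesterification by the tertiary alcohol may stall at equilibrium.
  - The allyl ester enolate may slowly rearrange on long heating.
- Fallback: it reverses the order of the two bond formations. It sets out from 4 and 5 and comes back at 7. Diallyl malonate 5 is half-saponified (KOH, one equivalent, allyl alcohol, rt, then cold acidification) to allyl hydrogen malonate F3. F3 acylates the tertiary hydroxyl of 4 with N,N'-dicyclohexylcarbodiimide in CH2Cl2 at 0 °C. This is a Steglich-type esterification that works with tertiary alcohols because malonic half esters react through a ketene. The product is allyl (3S)-1-iodo-3,7-dimethyloct-6-en-3-yl malonate F4. Cs2CO3 in dilute DMF at rt then closes the lactone ring by intramolecular 6-exo-tet C-alkylation, which cannot alkylate twice and is not an equilibrium.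

Further compounds
F1 | step 10 | 2-methyl-1-(2,4,6-trihydroxyphenyl)propan-1-one | CC(C)C(=O)c1c(O)cc(O)cc1O
F2 | step 9 | allyl 2-[(3S)-3-hydroxy-3,7-dimethyloct-6-en-1-yl]-8-methyl-3,5,7-trioxononanoate (C2 epimers) | CC(C)=CCC[C@](C)(O)CCC(C(=O)OCC=C)C(=O)CC(=O)CC(=O)C(C)C
F3 | step 4 | allyl hydrogen malonate | OC(=O)CC(=O)OCC=C
F4 | step 4 | allyl (3S)-1-iodo-3,7-dimethyloct-6-en-3-yl malonate | CC(C)=CCC[C@](C)(OC(=O)CC(=O)OCC=C)CCI
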